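In a one-step world, D + G → L + Z, L and Z rise together and neither passes the G charged.

- violet: D 0.38 M; G 0.0625 M; run made earlier
- flask: D 0.25 M; G 0.0625 M; time 2.5 d

violet run (percent of the D and G together charged)

| time / h | Z / % | L / % |
|---|---|---|
| 0.500 | 1.0 | 2.9 |
| 1.00 | 2.2 | 5.2 |
| 2.50 | 4.0 | 12.1 |
| 6.00 | 7.7 | 18.1 |

(readings scatter by 0.5 percentage points)

* ratio of Z to L at 12 min
* ratio of Z to L at 3.0 h
* ratio of Z to L at 2.5 d

- the numbers in the tables scatter with a standard deviation of 0.5 percentage points

Yet violet at 6.00 h reads L at 18.1 %, more than G's 14.1 % of the charge, while Z reads 7.7 %. These two numbers go together if D feeds L and G feeds Z, since D made up 85.9 % of the charge and Z at that time reads below G's share.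

We take each path as first order in its own substrate, so Z/L at a given time follows [G]/[D] as charged. We carry the charge shift, 0.182 from violet to this flask: the decadic logarithm of the factor by which charged [G]/[D] changes between two flasks, added to the logarithm of Z/L (the selectivity factor) at equal times.

Violet's summed readings give Z/L of 0.389, logarithm −0.410. Adding the shift gives −0.228, so our figure for the flask's early hours is 0.591. The time 2.5 d lies 10.0 times beyond violet's last reading, so we give no figure there.

The forecast differs from ours: 0.45 at 12 min (0.33 to 0.64), 0.45 at 3.0 h (0.35 to 0.62), both lower than our figure, and 0.5 at 2.5 d (0.33 to 0.8). Its ground: “No run separates these”.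

The flask gives 0.362 at 12 min, 0.533 at 3.0 h and 1.42 at 2.5 d.

D ⇌ L (K = 0.400, k = 0.0870 /h); L ⇌ J (K = 0.340, k = 0.310 /h); D ⇌ G (K = 0.560, k = 0.00300 /h); G → Z (k = 0.120 /h) At that last time, each step taken net, the flask makes L more slowly than it uses L up, at 0.254 of that rate, with L at 18.9 % and Z at 26.9 %. For a flask like this one but charged with 0.10 M of D, the shift from violet is 0.182 plus 0.398; that second term carries this flask's 0.362 at 12 min to 0.905, and that flask gives 0.904.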